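The route rests on reading the spiro carbon C3 of the ring-B isochromanone, which carries benzylic C4, lactone oxygen O2 and pyran oxygen O1', as the former carbonyl carbon of (R)-6-methyl-δ-valerolactone. In one operation a laterally lithiated ring-B o-toluate attacks that lactone, the lactol oxygen closes the isochromanone on the neighbouring ester, and acid settles the spiro centre in its anomerically favoured (S) form; the C4–C3 and O2–C1 bonds and the whole spiro ring system arise together. The precursor is methyl orsellinate with an extra oxygen beside the methyl group, allyl-protected there and benzyl-protected on the two original phenols. Ring A is attached afterwards by Ullmann etherification and depsidone lactonization.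

Key step: step 7

Remarks on the chemistry (assumptions):
- Stereochemistry: in the target the spiro carbon is (S) and the methyl-bearing carbon is (R). A chair pyran with equatorial methyl, axial lactone oxygen and equatorial benzylic carbon has exactly these descriptors, so acid equilibration is taken to deliver the target from the (R)-lactone.
- Protecting groups: because the spiro centre is set with acid, ring B carries only acid-stable ethers. The oxygen next to the methyl group is an allyl ether because it must later be freed without acid; a free phenol there could capture the ionized acylal carbon as a five-membered ketal. The two benzyl ethers leave together with the ring-A benzyl ester, so the ring-A ketone can stay masked as a dioxolane until the depsidone is closed.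

Step 1
Reactants: 1 (R)-propylene oxide; 2 ethyl propiolate
Product: 4 ethyl (R)-5-hydroxyhex-2-ynoate, via lithium (ethoxycarbonyl)ethynide 3 (not isolated)
Conditions: 2, n-BuLi, THF, −78 °C; BF3·OEt2, then 1, −78 °C; H2O
Reagents that add atoms: none
Why: The lithium acetylide opens the BF3-activated epoxide at its unsubstituted carbon (Yamaguchi–Hirao alkynylation), so the carbinol stereocentre is not touched and stays (R).

Step 2
Reactants: 4 ethyl (R)-5-hydroxyhex-2-ynoate
Product: 6 (R)-6-methyltetrahydro-2H-pyran-2-one, via ethyl (R)-5-hydroxyhexanoate 5 (not isolated)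
Conditions: H2 (1 atm), 10% Pd/C, EtOAc, rt; filter; p-TsOH·H2O (cat.), toluene, 80 °C
Reagents that add atoms: none
Why: Catalytic hydrogenation saturates the alkyne without affecting the remote carbinol, and acid-catalysed transesterification of the δ-hydroxy ester closes the six-membered lactone with loss of ethanol.

Step 3
Reactants: 7 methyl orsellinate (methyl 2,4-dihydroxy-6-methylbenzoate)
Product: 8 methyl 2,4-bis(benzyloxy)-6-methylbenzoate
Conditions: BnBr (2.4 equiv), K2CO3, DMF, 60 °C
Reagents that add atoms: benzyl bromide, BrCc1ccccc1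
Why: Williamson etherification of both phenoxides, with excess reagent and warming to bring in the chelated 2-OH.

Step 4
Reactants: 8 methyl 2,4-bis(benzyloxy)-6-methylbenzoate
Product: 9 methyl 4,6-bis(benzyloxy)-3-bromo-2-methylbenzoate
Conditions: NBS, MeCN, 0 °C to rt
Reagents that add atoms: N-bromosuccinimide, O=C1CCC(=O)N1Br
Why: Electrophilic aromatic bromination of the doubly activated ring should go to the position between the methyl group and the neighbouring benzyloxy group (para to the other ether), which is less congested than the position flanked by two benzyloxy groups, as is usual for orsellinate ethers.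

Step 5
Reactants: 9 methyl 4,6-bis(benzyloxy)-3-bromo-2-methylbenzoate
Product: 10 methyl 4,6-bis(benzyloxy)-3-hydroxy-2-methylbenzoate
Conditions: Pd2(dba)3 (2 mol%), t-BuXPhos (8 mol%), KOH, 1,4-dioxane/H2O, 100 °C; then dilute HCl
Reagents that add atoms: potassium hydroxide, [K+].[OH-]
Why: Palladium-catalysed hydroxylation of the aryl bromide (Buchwald C–O coupling with hydroxide) replaces bromine by OH, while the di-ortho-substituted methyl ester should resist saponification.

Step 6
Reactants: 10 methyl 4,6-bis(benzyloxy)-3-hydroxy-2-methylbenzoate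
Product: 11 methyl 3-(allyloxy)-4,6-bis(benzyloxy)-2-methylbenzoate
Conditions: allyl bromide, K2CO3, DMF, rt
Reagents that add atoms: allyl bromide, C=CCBr
Why: Williamson etherification of the single free phenol gives an allyl ether that is stable to base and acid and can be removed later with zerovalent palladium.

Step 7
Reactants: 11 methyl 3-(allyloxy)-4,6-bis(benzyloxy)-2-methylbenzoate; 6 (R)-6-methyltetrahydro-2H-pyran-2-one
Product: 14 (3S,6'R)-5-(allyloxy)-6,8-bis(benzyloxy)-6'-methyl-3',4',5',6'-tetrahydrospiro[isochromane-3,2'-pyran]-1-one, via laterally lithiated toluate 12 (not isolated), via lactol ester 13 (not isolated)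
Conditions: LiN(i-Pr)2 (1.2 equiv), THF, −78 °C; 6 (1.3 equiv), −78 to −20 °C; AcOH; then p-TsOH·H2O (10 mol%), CH2Cl2, rt
Reagents that add atoms: none
Why: The amide base removes a proton from the methyl group, which is acidified by conjugation with the ortho ester, and the benzylic anion 12 adds to the lactone carbonyl to give the lithium alkoxide of lactol 13. This alkoxide, or the lactol itself once acid is present, attacks the adjacent methyl ester and expels methoxide, closing the isochromanone ring by 6-exo-trig acyl substitution while the pyran ring stays intact. The closest known reaction type is the condensation of laterally lithiated o-toluates with aldehydes, esters and lactones to give 3,4-dihydroisocoumarins and their spiro acylals. The new spiro stereocentre is set under thermodynamic control: acid reversibly ionizes the acylal, and the chair pyran with equatorial (R)-methyl, axial lactone oxygen (anomeric effect) and equatorial benzylic carbon is the (S) isomer. The step needs lateral rather than ring or ether deprotonation, mono-addition and no self-condensation; the ester-conjugated methyl is by far the most acidic site, the lactolate does not release a ketone at low temperature, and the di-ortho-substituted ester is shielded from intermolecular attack. All ring-B ethers are acid-stable, so the equilibration can be driven to completion.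

Step 8
Reactants: 15 hexanoyl chloride
Product: 16 N-methoxy-N-methylhexanamide
Conditions: MeNHOMe·HCl, K2CO3, EtOAc/H2O, 0 °C to rt
Reagents that add atoms: N,O-dimethylhydroxylamine hydrochloride, CNOC.Cl
Why: Schotten–Baumann acylation of the hydroxylamine by the acid chloride gives the Weinreb amide.

Step 9
Reactants: 17 4-methoxy-2-methylaniline
Product: 18 2-bromo-4-methoxy-6-methylaniline
Conditions: NBS, MeCN, 0 °C
Reagents that add atoms: N-bromosuccinimide, O=C1CCC(=O)N1Br
Why: Electrophilic bromination is steered by the amino group to its only free ortho position, its para position being occupied by the methoxy group.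

Step 10
Reactants: 18 2-bromo-4-methoxy-6-methylaniline
Product: 20 1-bromo-2-iodo-5-methoxy-3-methylbenzene, via arenediazonium chloride 19 (not isolated)
Conditions: NaNO2, aq. HCl, 0 °C; then KI, 0 °C to rt
Reagents that add atoms: potassium iodide, [K+].[I-]
Why: Diazotization followed by Sandmeyer-type displacement of N2 by iodide puts iodine on the carbon that carried nitrogen.

Step 11
Reactants: 20 1-bromo-2-iodo-5-methoxy-3-methylbenzene; 21 benzyl chloroformate
Product: 23 benzyl 2-bromo-4-methoxy-6-methylbenzoate, via arylmagnesium chloride 22 (not isolated)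
Conditions: i-PrMgCl·LiCl, THF, −30 °C; 21, −30 to 0 °C
Reagents that add atoms: none
Why: Iodine–magnesium exchange (Knochel turbo-Grignard) is selective for iodine over bromine, and the hindered arylmagnesium is acylated once by the chloroformate to give the benzyl ester.

Step 12
Reactants: 23 benzyl 2-bromo-4-methoxy-6-methylbenzoate; 16 N-methoxy-N-methylhexanamide
Product: 25 benzyl 2-bromo-4-methoxy-6-(2-oxoheptyl)benzoate, via laterally lithiated toluate 24 (not isolated)
Conditions: LiN(i-Pr)2 (1.1 equiv), THF, −78 °C; 16, −78 to −40 °C; AcOH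
Reagents that add atoms: none
Why: Lateral lithiation of the o-toluate and acylation by the Weinreb amide, which releases the ketone only on quench, so neither over-addition nor proton transfer to the anion should interfere.

Step 13
Reactants: 25 benzyl 2-bromo-4-methoxy-6-(2-oxoheptyl)benzoate
Product: 26 benzyl 2-bromo-4-methoxy-6-[(2-pentyl-1,3-dioxolan-2-yl)methyl]benzoate
Conditions: (TMSOCH2)2, TMSOTf (5 mol%), CH2Cl2, −78 to −20 °C
Reagents that add atoms: 1,2-bis(trimethylsilyloxy)ethane, C[Si](C)(C)OCCO[Si](C)(C)C
Why: Noyori ketalization forms the dioxolane under aprotic low-temperature conditions that should not let the neighbouring ester cyclize onto the ketone.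

Step 14
Reactants: 14 (3S,6'R)-5-(allyloxy)-6,8-bis(benzyloxy)-6'-methyl-3',4',5',6'-tetrahydrospiro[isochromane-3,2'-pyran]-1-one
Product: 27 (3S,6'R)-6,8-bis(benzyloxy)-5-hydroxy-6'-methyl-3',4',5',6'-tetrahydrospiro[isochromane-3,2'-pyran]-1-one
Conditions: Pd(PPh3)4 (5 mol%), morpholine, THF, rt
Reagents that add atoms: none
Why: Zerovalent palladium ionizes the allyl aryl ether to a π-allyl complex that morpholine traps (Tsuji–Trost deallylation), freeing the phenol without acid and leaving benzyl ethers and the acylal intact.

Step 15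
Reactants: 27 (3S,6'R)-6,8-bis(benzyloxy)-5-hydroxy-6'-methyl-3',4',5',6'-tetrahydrospiro[isochromane-3,2'-pyran]-1-one; 26 benzyl 2-bromo-4-methoxy-6-[(2-pentyl-1,3-dioxolan-2-yl)methyl]benzoate
Product: 28 benzyl 2-{[(3S,6'R)-6,8-bis(benzyloxy)-6'-methyl-1-oxo-3',4',5',6'-tetrahydrospiro[isochromane-3,2'-pyran]-5-yl]oxy}-4-methoxy-6-[(2-pentyl-1,3-dioxolan-2-yl)methyl]benzoate
Conditions: CuI (20 mol%), picolinic acid (40 mol%), K3PO4, DMSO, 80 °C; pH 7 work-up
Reagents that add atoms: none
Why: Ullmann-type copper-catalysed O-arylation of a hindered phenol with the picolinic acid ligand, helped by the ester ortho to the bromine.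

Step 16
Reactants: 28 the diaryl ether of step 15
Product: 29 2-{[(3S,6'R)-6,8-dihydroxy-6'-methyl-1-oxo-3',4',5',6'-tetrahydrospiro[isochromane-3,2'-pyran]-5-yl]oxy}-4-methoxy-6-[(2-pentyl-1,3-dioxolan-2-yl)methyl]benzoic acid
Conditions: H2 (1 atm), 10% Pd/C, EtOAc, rt; filtrate used at once
Reagents that add atoms: none
Why: Hydrogenolysis removes both benzyl ethers and the benzyl ester in one neutral operation and leaves the diaryl ether, lactone, acylal and dioxolane untouched.

Step 17
Reactants: 29 the dihydroxy acid of step 16
Product: 30 depsidone ketal: the target with its ketone as the 1,3-dioxolane, spiro carbon (S), methyl-bearing carbon (R)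
Conditions: DCC, DMAP (cat.), CH2Cl2 (0.005 M), 0 °C to rt
Reagents that add atoms: none
Why: Carbodiimide activation of the acid and attack by the phenol ortho to the diaryl ether oxygen (Steglich-type lactonization) close the seven-membered depsidone ring; the chelated second phenol cannot reach the acyl group, and the masked ketone cannot form an isocoumarin.

Step 18
Reactants: 30 depsidone ketal
Product: 31 target CNP0301127.1, spiro carbon (S), methyl-bearing carbon (R)
Conditions: 1 M HCl, THF, rt
Reagents that add atoms: water, O
Why: Acid-catalysed hydrolysis of the dioxolane releases the ketone, and the same acid can only return the spiro acylal to its anomerically preferred (S) configuration.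

Compound list
1 | (R)-propylene oxide | C[C@@H]1CO1 | starting material
2 | ethyl propiolate | C#CC(=O)OCC | starting material
3 | lithium (ethoxycarbonyl)ethynide | [Li]C#CC(=O)OCC | intermediate
4 | ethyl (R)-5-hydroxyhex-2-ynoate | C[C@@H](O)CC#CC(=O)OCC | intermediate
5 | ethyl (R)-5-hydroxyhexanoate | C[C@@H](O)CCCC(=O)OCC | intermediate
6 | (R)-6-methyltetrahydro-2H-pyran-2-one | O=C1CCC[C@@H](C)O1 | intermediate
7 | methyl orsellinate | COC(=O)c1c(C)cc(O)cc1O | starting material
8 | methyl 2,4-bis(benzyloxy)-6-methylbenzoate | COC(=O)c1c(C)cc(OCc2ccccc2)cc1OCc1ccccc1 | intermediate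
9 | methyl 4,6-bis(benzyloxy)-3-bromo-2-methylbenzoate | COC(=O)c1c(C)c(Br)c(OCc2ccccc2)cc1OCc1ccccc1 | intermediate
10 | methyl 4,6-bis(benzyloxy)-3-hydroxy-2-methylbenzoate | COC(=O)c1c(C)c(O)c(OCc2ccccc2)cc1OCc1ccccc1 | intermediate
11 | methyl 3-(allyloxy)-4,6-bis(benzyloxy)-2-methylbenzoate | COC(=O)c1c(C)c(OCC=C)c(OCc2ccccc2)cc1OCc1ccccc1 | intermediate
12 | laterally lithiated toluate from 11 | [Li]Cc1c(OCC=C)c(OCc2ccccc2)cc(OCc2ccccc2)c1C(=O)OC | intermediate
13 | lactol ester: methyl 3-(allyloxy)-4,6-bis(benzyloxy)-2-{[(6R)-2-hydroxy-6-methyltetrahydropyran-2-yl]methyl}benzoate, formed as its lithium alkoxide, lactol carbon undefined | COC(=O)c1c(CC2(O)CCC[C@@H](C)O2)c(OCC=C)c(OCc2ccccc2)cc1OCc1ccccc1 | intermediate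
14 | (3S,6'R)-5-(allyloxy)-6,8-bis(benzyloxy)-6'-methyl-3',4',5',6'-tetrahydrospiro[isochromane-3,2'-pyran]-1-one | C=CCOc1c(OCc2ccccc2)cc(OCc2ccccc2)c2c1C[C@]1(CCC[C@@H](C)O1)OC2=O | intermediate
15 | hexanoyl chloride | CCCCCC(=O)Cl | starting material
16 | N-methoxy-N-methylhexanamide | CCCCCC(=O)N(C)OC | intermediate
17 | 4-methoxy-2-methylaniline | COc1ccc(N)c(C)c1 | starting material
18 | 2-bromo-4-methoxy-6-methylaniline | COc1cc(C)c(N)c(Br)c1 | intermediate
19 | 2-bromo-4-methoxy-6-methylbenzenediazonium chloride | COc1cc(C)c([N+]#N)c(Br)c1.[Cl-] | intermediate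
20 | 1-bromo-2-iodo-5-methoxy-3-methylbenzene | COc1cc(C)c(I)c(Br)c1 | intermediate
21 | benzyl chloroformate | O=C(Cl)OCc1ccccc1 | starting material
22 | (2-bromo-4-methoxy-6-methylphenyl)magnesium chloride | COc1cc(C)c([Mg]Cl)c(Br)c1 | intermediate
23 | benzyl 2-bromo-4-methoxy-6-methylbenzoate | COc1cc(C)c(C(=O)OCc2ccccc2)c(Br)c1 | intermediate
24 | laterally lithiated toluate from 23 | [Li]Cc1cc(OC)cc(Br)c1C(=O)OCc1ccccc1 | intermediate
25 | benzyl 2-bromo-4-methoxy-6-(2-oxoheptyl)benzoate | CCCCCC(=O)Cc1cc(OC)cc(Br)c1C(=O)OCc1ccccc1 | intermediate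
26 | benzyl 2-bromo-4-methoxy-6-[(2-pentyl-1,3-dioxolan-2-yl)methyl]benzoate | CCCCCC1(Cc2cc(OC)cc(Br)c2C(=O)OCc2ccccc2)OCCO1 | intermediate
27 | (3S,6'R)-6,8-bis(benzyloxy)-5-hydroxy-6'-methyl-3',4',5',6'-tetrahydrospiro[isochromane-3,2'-pyran]-1-one | Oc1c(OCc2ccccc2)cc(OCc2ccccc2)c2c1C[C@]1(CCC[C@@H](C)O1)OC2=O | intermediate
28 | diaryl ether: benzyl 2-{[(3S,6'R)-6,8-bis(benzyloxy)-6'-methyl-1-oxo-3',4',5',6'-tetrahydrospiro[isochromane-3,2'-pyran]-5-yl]oxy}-4-methoxy-6-[(2-pentyl-1,3-dioxolan-2-yl)methyl]benzoate | CCCCCC1(Cc2cc(OC)cc(Oc3c(OCc4ccccc4)cc(OCc4ccccc4)c4c3C[C@]3(CCC[C@@H](C)O3)OC4=O)c2C(=O)OCc2ccccc2)OCCO1 | intermediate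
29 | dihydroxy acid: 2-{[(3S,6'R)-6,8-dihydroxy-6'-methyl-1-oxo-3',4',5',6'-tetrahydrospiro[isochromane-3,2'-pyran]-5-yl]oxy}-4-methoxy-6-[(2-pentyl-1,3-dioxolan-2-yl)methyl]benzoic acid | CCCCCC1(Cc2cc(OC)cc(Oc3c(O)cc(O)c4c3C[C@]3(CCC[C@@H](C)O3)OC4=O)c2C(=O)O)OCCO1 | intermediate
30 | depsidone ketal (target with the ketone as 1,3-dioxolane; spiro S, methyl carbinol R) | CCCCCC1(OCCO1)Cc1cc(OC)cc2c1C(=O)Oc1cc(O)c3c(c1O2)C[C@]1(CCC[C@@H](C)O1)OC3=O | intermediate
31 | CNP0301127.1 (spiro S, methyl carbinol R) | CCCCCC(=O)Cc1cc(OC)cc2c1C(=O)Oc1cc(O)c3c(c1O2)C[C@]1(CCC[C@@H](C)O1)OC3=O | target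

Total step count: 18.
Longest linear sequence: 10 steps (3, 4, 5, 6, 7, 14, 15, 16, 17, 18) from methyl orsellinate.

Steps most likely to fail

Step 7. The benzylic anion may take a proton from the α-position of the lactone in place of adding to its carbonyl, or the adduct may stop at open-chain or dehydrated (isocoumarin) stages that close slowly. The fallback separates acylation from ring closure and sets out from 6 and 11. Lactone 6 is opened with MeNHOMe·HCl and AlMe3 to (R)-5-hydroxy-N-methoxy-N-methylhexanamide F1, which is silylated (TBSCl, imidazole) to (R)-5-(tert-butyldimethylsilyloxy)-N-methoxy-N-methylhexanamide F2. The lithiated toluate from 11 is acylated by F2 to the open-chain keto ester methyl 3-(allyloxy)-4,6-bis(benzyloxy)-2-[(6R)-6-(tert-butyldimethylsilyloxy)-2-oxoheptyl]benzoate F3. Aqueous HF in MeCN followed by p-TsOH·H2O in CH2Cl2 then removes the silyl group and closes pyran and lactone under the same thermodynamic control, returning to the route at 14.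

Step 15. The phenoxide is flanked on both sides, so C–O coupling may be slow; during prolonged heating with base the acylal may ionize and be captured by the neighbouring phenoxide as a five-membered aryl ketal. The fallback replaces the aryl halide coupling by an oxidative coupling at room temperature and sets out from 26 and 27. Miyaura borylation of 26 (B2pin2, KOAc, Pd(dppf)Cl2, dioxane, 90 °C) gives benzyl 4-methoxy-2-[(2-pentyl-1,3-dioxolan-2-yl)methyl]-6-(4,4,5,5-tetramethyl-1,3,2-dioxaborolan-2-yl)benzoate F4. Chan–Lam coupling of F4 with 27 (Cu(OAc)2, pyridine, 4 Å molecular sieves, air, CH2Cl2, rt) returns to the route at 28.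

Step 5. Oxidative addition and C–O reductive elimination at a bromide flanked by methyl and benzyloxy groups may be slow, which would let protodebromination or partial saponification by hot hydroxide compete. The fallback goes through boron and sets out from 9. Miyaura borylation (B2pin2, KOAc, Pd(OAc)2, SPhos, dioxane, 90 °C) gives methyl 4,6-bis(benzyloxy)-2-methyl-3-(4,4,5,5-tetramethyl-1,3,2-dioxaborolan-2-yl)benzoate F5. Oxidation of F5 with H2O2 and aqueous NaOH in THF at 0 °C returns to the route at 10.

Further compounds
F1 | step 7 | (R)-5-hydroxy-N-methoxy-N-methylhexanamide | C[C@@H](O)CCCC(=O)N(C)OC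
F2 | step 7 | (R)-5-(tert-butyldimethylsilyloxy)-N-methoxy-N-methylhexanamide | C[C@@H](O[Si](C)(C)C(C)(C)C)CCCC(=O)N(C)OC
F3 | step 7 | methyl 3-(allyloxy)-4,6-bis(benzyloxy)-2-[(6R)-6-(tert-butyldimethylsilyloxy)-2-oxoheptyl]benzoate | COC(=O)c1c(CC(=O)CCC[C@@H](C)O[Si](C)(C)C(C)(C)C)c(OCC=C)c(OCc2ccccc2)cc1OCc1ccccc1
F4 | step 15 | benzyl 4-methoxy-2-[(2-pentyl-1,3-dioxolan-2-yl)methyl]-6-(4,4,5,5-tetramethyl-1,3,2-dioxaborolan-2-yl)benzoate | CCCCCC1(Cc2cc(OC)cc(B3OC(C)(C)C(C)(C)O3)c2C(=O)OCc2ccccc2)OCCO1
F5 | step 5 | methyl 4,6-bis(benzyloxy)-2-methyl-3-(4,4,5,5-tetramethyl-1,3,2-dioxaborolan-2-yl)benzoate | COC(=O)c1c(C)c(B2OC(C)(C)C(C)(C)O2)c(OCc2ccccc2)cc1OCc1ccccc1
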